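Locants: octahydro-2H-chromene numbering of the target, O1, C2 (vinyl, Me), C3, C4, C4a (H), C5 (Me, CH2CO2H), C6 (H, CMe2CO2H), C7, C8, C8a (Me). Target 27 ⇐ aldehyde ester 25 by CHO → CO2H and ester hydrolysis.
25 ⇐ acyclic (Z)-enal 22 in one Lewis-acid cascade: bond C4a–C5 closes the cyclohexane first, bond O1–C8a closes the oxane last.
Enabling feature: C5 is β to the carboxyl carbon of its CH2CO2H arm, so C5=CH–CHO is a conjugate acceptor; C4a/C8a are the two carbons of a Z-trisubstituted olefin reached from C5 through C6–C7–C8, and the C2 hydroxyl reaches C8a through C3–C4–C4a. The cis-fused oxane (C4 axial, O1 equatorial on the cyclohexane chair, methyls at C5 and C8a syn) is the anti adduct of that Z olefin.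
22 ⇐ 9 + 18 by B-alkyl Suzuki coupling (bond C8–C8a); 9 from (R)-linalool (brings C2) by ozonolysis and Z-selective iodo-olefination.
18 ⇐ Ir-catalysed asymmetric allylic alkylation of dienyl carbonate 16 with the isobutyrate silyl ketene acetal 17 (sets C6, installs CMe2CO2Me); 16 from 12 + 14 by Suzuki coupling.

Key step: step 12

Remark 1: (R)-(−)-linalool of high enantiomeric purity is assumed, since its carbinol carbon becomes C2 of the target unchanged.
Remark 2: the (Ra,R,R) enantiomer of the BINOL/bis(1-phenylethyl)amine phosphoramidite is assumed to deliver the (3R) product in step 8; its antipode is used if the established model for this catalyst class assigns the opposite sense.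

Step 1
Reactants: 1 (R)-(−)-linalool
Product: 2 (3R)-3,7-dimethyl-3-[(triethylsilyl)oxy]octa-1,6-diene
Conditions: TESOTf, 2,6-lutidine, CH2Cl2, −78 → 0 °C
Reagents that add atoms: triethylsilyl triflate, CC[Si](CC)(CC)OS(=O)(=O)C(F)(F)F
Why: Silylation of a hindered tertiary alcohol with a silyl triflate and a hindered pyridine base is standard, and the chiral-pool stereocentre is not touched.

Step 2
Reactants: 2 (3R)-3,7-dimethyl-3-[(triethylsilyl)oxy]octa-1,6-diene
Product: 4 (4R)-4-methyl-4-[(triethylsilyl)oxy]hex-5-enal, via secondary ozonide 3 (not isolated)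
Conditions: O3, CH2Cl2, −78 °C (Sudan III end point); then PPh3, −78 °C → rt
Reagents that add atoms: ozone, O=[O+][O-]
Why: Chemoselective ozonolysis should work because the electron-rich trisubstituted olefin reacts far faster than the vinyl group beside the silyloxy-bearing carbon, and reductive work-up of the ozonide gives the aldehyde.

Step 3
Reactants: 4 (4R)-4-methyl-4-[(triethylsilyl)oxy]hex-5-enal; 5 ethyltriphenylphosphonium iodide
Product: 9 (3R,6Z)-7-iodo-3-methyl-3-[(triethylsilyl)oxy]octa-1,6-diene, via ethylidenetriphenylphosphorane 6 (not isolated), via (1-iodoethyl)triphenylphosphonium iodide 7 (not isolated), via (1-iodoethylidene)triphenylphosphorane 8 (not isolated)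
Conditions: 5, n-BuLi, THF, 0 °C; I2, −78 °C; NaHMDS, −78 → −20 °C; then 4, −78 → −20 °C
Reagents that add atoms: iodine, II
Why: In this Stork–Zhao-type α-iodo Wittig olefination the non-stabilised iodo ylide should add under kinetic control to give the (Z)-2-iodoalk-2-ene (iodine cis to the chain), which fixes the geometry of the later Z olefin.

Step 4
Reactants: 10 but-2-yn-1-ol
Product: 12 (2Z)-3-iodobut-2-en-1-ol, via cyclic alkenylalanate 11 (not isolated)
Conditions: Red-Al, THF, 0 °C → rt; then I2, THF, −78 → 0 °C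
Reagents that add atoms: iodine, II
Why: Alkoxide-directed trans-hydroalumination of the propargylic alcohol (five-membered alanate) followed by iodinolysis of the C–Al bond with retention should give the (Z)-3-iodo allylic alcohol.

Step 5
Reactants: 12 (2Z)-3-iodobut-2-en-1-ol
Product: 13 tert-butyl{[(2Z)-3-iodobut-2-en-1-yl]oxy}dimethylsilane
Conditions: TBSCl, imidazole, CH2Cl2, rt
Reagents that add atoms: tert-butyldimethylsilyl chloride, CC(C)(C)[Si](C)(C)Cl
Why: This is a standard silylation of a primary alcohol, and the iodoalkene geometry is not affected.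

Step 6
Reactants: 13 tert-butyl{[(2Z)-3-iodobut-2-en-1-yl]oxy}dimethylsilane; 14 (2E)-3-(4,4,5,5-tetramethyl-1,3,2-dioxaborolan-2-yl)prop-2-en-1-ol
Product: 15 (2E,4Z)-6-[(tert-butyldimethylsilyl)oxy]-4-methylhexa-2,4-dien-1-ol
Conditions: Pd(PPh3)4 (5 mol %), aq. K3PO4, THF, 50 °C
Reagents that add atoms: none
Why: The alkenyl–alkenyl Suzuki–Miyaura coupling goes with retention at both partners and tolerates the free hydroxyl, so the (2E,4Z)-diene should form with defined geometry.

Step 7
Reactants: 15 (2E,4Z)-6-[(tert-butyldimethylsilyl)oxy]-4-methylhexa-2,4-dien-1-ol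
Product: 16 (2E,4Z)-6-[(tert-butyldimethylsilyl)oxy]-4-methylhexa-2,4-dien-1-yl methyl carbonate
Conditions: ClCO2Me, pyridine, CH2Cl2, 0 °C
Reagents that add atoms: methyl chloroformate, COC(=O)Cl
Why: Acylation of the primary allylic alcohol with a chloroformate is routine and provides the leaving group for the allylic substitution.

Step 8
Reactants: 16 (2E,4Z)-6-[(tert-butyldimethylsilyl)oxy]-4-methylhexa-2,4-dien-1-yl methyl carbonate; 17 1-methoxy-2-methyl-1-[(trimethylsilyl)oxy]prop-1-ene
Product: 18 methyl (3R,4Z)-6-[(tert-butyldimethylsilyl)oxy]-3-ethenyl-2,2,4-trimethylhex-4-enoate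
Conditions: [Ir(cod)Cl]2 (2 mol %), (Ra,R,R)-phosphoramidite (4 mol %, pre-activated with n-PrNH2), 17 (1.5 equiv), THF, rt
Reagents that add atoms: none
Why: In this iridium-catalysed asymmetric allylic alkylation with a silyl ketene acetal the cyclometalated Ir–allyl complex should be attacked at its substituted terminus (branched product), the chiral catalyst face sets the new C-3 stereocentre, and the methoxide released from the carbonate desilylates the ketene acetal.

Step 9
Reactants: 18 methyl (3R,4Z)-6-[(tert-butyldimethylsilyl)oxy]-3-ethenyl-2,2,4-trimethylhex-4-enoate; 9 (3R,6Z)-7-iodo-3-methyl-3-[(triethylsilyl)oxy]octa-1,6-diene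
Product: 20 methyl (3R,6Z,10R)-3-{(2Z)-4-[(tert-butyldimethylsilyl)oxy]but-2-en-2-yl}-2,2,6,10-tetramethyl-10-[(triethylsilyl)oxy]dodeca-6,11-dienoate, via B-alkyl-9-BBN borane 19 (not isolated)
Conditions: 9-BBN-H, THF, 0 °C → rt; then 9, Pd(dppf)Cl2 (5 mol %), AsPh3, Cs2CO3, DMF/H2O, rt
Reagents that add atoms: none
Why: 9-BBN should hydroborate only the monosubstituted vinyl group (anti-Markovnikov), and the B-alkyl Suzuki–Miyaura coupling with the (Z)-iodoalkene goes with retention, so the Z-trisubstituted olefin forms with defined geometry and no stereocentre is touched.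

Step 10
Reactants: 20 methyl (3R,6Z,10R)-3-{(2Z)-4-[(tert-butyldimethylsilyl)oxy]but-2-en-2-yl}-2,2,6,10-tetramethyl-10-[(triethylsilyl)oxy]dodeca-6,11-dienoate
Product: 21 methyl (3R,6Z,10R)-10-hydroxy-3-[(2Z)-4-hydroxybut-2-en-2-yl]-2,2,6,10-tetramethyldodeca-6,11-dienoate
Conditions: TBAF, AcOH (1:1), THF, 0 °C → rt
Reagents that add atoms: none
Why: Fluoride should cleave both silyl ethers, and the acetic acid buffer keeps the medium from promoting lactonisation onto the hindered ester or olefin migration.

Step 11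
Reactants: 21 methyl (3R,6Z,10R)-10-hydroxy-3-[(2Z)-4-hydroxybut-2-en-2-yl]-2,2,6,10-tetramethyldodeca-6,11-dienoate
Product: 22 methyl (3R,6Z,10R)-10-hydroxy-2,2,6,10-tetramethyl-3-[(2Z)-4-oxobut-2-en-2-yl]dodeca-6,11-dienoate
Conditions: TEMPO (10 mol %), PhI(OAc)2, CH2Cl2, 0 °C → rt; used at once
Reagents that add atoms: none
Why: The TEMPO/PhI(OAc)2 oxidation should convert only the primary allylic alcohol (the tertiary alcohol cannot react) under conditions known to preserve Z-enal geometry, as in the oxidation of nerol to neral.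

Step 12
Reactants: 22 methyl (3R,6Z,10R)-10-hydroxy-2,2,6,10-tetramethyl-3-[(2Z)-4-oxobut-2-en-2-yl]dodeca-6,11-dienoate
Product: 25 methyl 2-[(2R,4aS,5S,6R,8aR)-2-ethenyl-2,5,8a-trimethyl-5-(2-oxoethyl)octahydro-2H-chromen-6-yl]-2-methylpropanoate, via chloro(methyl)aluminium alkoxide 23 (not isolated), via bicyclic aluminium enolate 24 (not isolated)
Conditions: Me2AlCl (2.5 equiv), CH2Cl2 (0.01 M), −78 → −40 °C; aq. Rochelle salt
Reagents that add atoms: none
Why: Me2AlCl first turns the tertiary hydroxyl into its chloro(methyl)aluminium alkoxide 23 (methane lost, no free protons) and a second equivalent binds the aldehyde, so that the fully substituted β-carbon of the (Z)-enal becomes a tertiary 1-oxyallyl cation; the Z-trisubstituted olefin attacks it through its CH terminus, and the tertiary cation so formed is captured by the alkoxide oxygen to give enolate 24, which is protonated on work-up. The closest known reaction type is the alkylaluminium-halide-induced conjugate cation–olefin cyclisation of β,β-disubstituted enones and enals, ended here as in hydroxyl-terminated polyene cyclisations (homofarnesol to ambroxide, geranyllinalool to manoyl oxide). The cyclohexane closes first by 6-endo attack of the olefin (6-exo with respect to the enal) through a chair transition state, and the oxane closes last by 6-endo capture of the cation by oxygen, anti to the new C–C bond. C5 is set by allylic 1,3-strain, because the aldehyde carbon cis to C6 holds H-6 in the enal plane, so the olefin adds anti to the CMe2CO2Me group and the C5 methyl ends axial and trans to H-6; C4a and C8a follow from stereospecific anti addition across the Z olefin in that chair, which puts C4 axial and O1 equatorial (cis-fused oxane, methyls at C5 and C8a syn), while the absolute sense comes from C6 and C2 is carried in from linalool. The step needs β-attack instead of carbonyl attack (only the six-membered ring is within reach), oxygen capture instead of proton loss or 1,2-shift (capture is intramolecular and six-membered, and H-4a is equatorial and off the axis of the empty orbital), an enal that keeps its Z geometry and a tertiary allylic C–O bond that does not ionise (both served by −78 °C, the alkoxide in place of the free alcohol and the proton-scavenging Me–Al bond).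

Step 13
Reactants: 25 methyl 2-[(2R,4aS,5S,6R,8aR)-2-ethenyl-2,5,8a-trimethyl-5-(2-oxoethyl)octahydro-2H-chromen-6-yl]-2-methylpropanoate
Product: 26 [(2R,4aS,5S,6R,8aR)-2-ethenyl-6-(1-methoxy-2-methyl-1-oxopropan-2-yl)-2,5,8a-trimethyloctahydro-2H-chromen-5-yl]acetic acid
Conditions: NaClO2, NaH2PO4, 2-methylbut-2-ene, t-BuOH/H2O, 0 °C → rt
Reagents that add atoms: sodium chlorite, [Na+].[O-]Cl=O
Why: The Pinnick oxidation should convert the aldehyde into the acid without touching the vinyl group (the scavenger removes hypochlorous acid) or any stereocentre.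

Step 14
Reactants: 26 [(2R,4aS,5S,6R,8aR)-2-ethenyl-6-(1-methoxy-2-methyl-1-oxopropan-2-yl)-2,5,8a-trimethyloctahydro-2H-chromen-5-yl]acetic acid
Product: 27 2-[(2R,4aS,5S,6R,8aR)-5-(carboxymethyl)-2-ethenyl-2,5,8a-trimethyloctahydro-2H-chromen-6-yl]-2-methylpropanoic acid
Conditions: KOH, DMSO/H2O, 110 °C; then 1 M HCl to pH 3, 0 °C
Reagents that add atoms: potassium hydroxide, [K+].[OH-]
Why: Saponification of the hindered α,α-dimethyl ester needs forcing hydroxide conditions, which the ether, the vinyl group and the non-epimerisable stereocentres should tolerate, and mild acidification gives the diacid.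

Compound list
1 | (R)-(−)-linalool, (3R)-3,7-dimethylocta-1,6-dien-3-ol | C=C[C@@](O)(C)CCC=C(C)C | starting material
2 | (3R)-3,7-dimethyl-3-[(triethylsilyl)oxy]octa-1,6-diene | C=C[C@@](O[Si](CC)(CC)CC)(C)CCC=C(C)C | intermediate
3 | secondary ozonide of 2 at the trisubstituted olefin, 3-{(3R)-3-methyl-3-[(triethylsilyl)oxy]pent-4-en-1-yl}-5,5-dimethyl-1,2,4-trioxolane (formed in the flask) | C=C[C@@](O[Si](CC)(CC)CC)(C)CCC1OOC(C)(C)O1 | intermediate
4 | (4R)-4-methyl-4-[(triethylsilyl)oxy]hex-5-enal | C=C[C@@](O[Si](CC)(CC)CC)(C)CCC=O | intermediate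
5 | ethyltriphenylphosphonium iodide | CC[P+](c1ccccc1)(c1ccccc1)c1ccccc1.[I-] | starting material
6 | ethylidenetriphenylphosphorane (formed in the flask) | CC=P(c1ccccc1)(c1ccccc1)c1ccccc1 | intermediate
7 | (1-iodoethyl)triphenylphosphonium iodide (formed in the flask) | CC(I)[P+](c1ccccc1)(c1ccccc1)c1ccccc1.[I-] | intermediate
8 | (1-iodoethylidene)triphenylphosphorane (formed in the flask) | CC(I)=P(c1ccccc1)(c1ccccc1)c1ccccc1 | intermediate
9 | (3R,6Z)-7-iodo-3-methyl-3-[(triethylsilyl)oxy]octa-1,6-diene | C=C[C@@](O[Si](CC)(CC)CC)(C)CC/C=C(\I)C | intermediate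
10 | but-2-yn-1-ol | CC#CCO | starting material
11 | cyclic alkenylalanate, sodium 2,2-bis(2-methoxyethoxy)-3-methyl-2,5-dihydro-1,2-oxaaluminol-2-uide (formed in the flask) | CC1=CCO[Al-]1(OCCOC)OCCOC.[Na+] | intermediate
12 | (2Z)-3-iodobut-2-en-1-ol | C/C(I)=C/CO | intermediate
13 | tert-butyl{[(2Z)-3-iodobut-2-en-1-yl]oxy}dimethylsilane | C/C(I)=C/CO[Si](C)(C)C(C)(C)C | intermediate
14 | (2E)-3-(4,4,5,5-tetramethyl-1,3,2-dioxaborolan-2-yl)prop-2-en-1-ol | OC/C=C/B1OC(C)(C)C(C)(C)O1 | starting material
15 | (2E,4Z)-6-[(tert-butyldimethylsilyl)oxy]-4-methylhexa-2,4-dien-1-ol | OC/C=C/C(C)=C\CO[Si](C)(C)C(C)(C)C | intermediate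
16 | (2E,4Z)-6-[(tert-butyldimethylsilyl)oxy]-4-methylhexa-2,4-dien-1-yl methyl carbonate | COC(=O)OC/C=C/C(C)=C\CO[Si](C)(C)C(C)(C)C | intermediate
17 | 1-methoxy-2-methyl-1-[(trimethylsilyl)oxy]prop-1-ene | COC(O[Si](C)(C)C)=C(C)C | starting material
18 | methyl (3R,4Z)-6-[(tert-butyldimethylsilyl)oxy]-3-ethenyl-2,2,4-trimethylhex-4-enoate | C=C[C@@H](C(C)(C)C(=O)OC)/C(C)=C\CO[Si](C)(C)C(C)(C)C | intermediate
19 | methyl (3R,4Z)-3-[2-(9-borabicyclo[3.3.1]nonan-9-yl)ethyl]-6-[(tert-butyldimethylsilyl)oxy]-2,2,4-trimethylhex-4-enoate (formed in the flask) | C(C[C@@H](C(C)(C)C(=O)OC)/C(C)=C\CO[Si](C)(C)C(C)(C)C)B1C2CCCC1CCC2 | intermediate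
20 | methyl (3R,6Z,10R)-3-{(2Z)-4-[(tert-butyldimethylsilyl)oxy]but-2-en-2-yl}-2,2,6,10-tetramethyl-10-[(triethylsilyl)oxy]dodeca-6,11-dienoate | C=C[C@@](O[Si](CC)(CC)CC)(C)CC/C=C(/C)CC[C@@H](C(C)(C)C(=O)OC)/C(C)=C\CO[Si](C)(C)C(C)(C)C | intermediate
21 | methyl (3R,6Z,10R)-10-hydroxy-3-[(2Z)-4-hydroxybut-2-en-2-yl]-2,2,6,10-tetramethyldodeca-6,11-dienoate | C=C[C@@](O)(C)CC/C=C(/C)CC[C@@H](C(C)(C)C(=O)OC)/C(C)=C\CO | intermediate
22 | methyl (3R,6Z,10R)-10-hydroxy-2,2,6,10-tetramethyl-3-[(2Z)-4-oxobut-2-en-2-yl]dodeca-6,11-dienoate | C=C[C@@](O)(C)CC/C=C(/C)CC[C@@H](C(C)(C)C(=O)OC)/C(C)=C\C=O | intermediate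
23 | chloro(methyl)aluminium alkoxide of 22 at the tertiary oxygen (formed in the flask) | C=C[C@@](O[Al](C)Cl)(C)CC/C=C(/C)CC[C@@H](C(C)(C)C(=O)OC)/C(C)=C\C=O | intermediate
24 | chloro(methyl)aluminium enolate of aldehyde 25, bicyclic (formed in the flask) | C=C[C@@]1(C)CC[C@H]2[C@@](C)(C=CO[Al](C)Cl)[C@H](C(C)(C)C(=O)OC)CC[C@@]2(C)O1 | intermediate
25 | methyl 2-[(2R,4aS,5S,6R,8aR)-2-ethenyl-2,5,8a-trimethyl-5-(2-oxoethyl)octahydro-2H-chromen-6-yl]-2-methylpropanoate | C=C[C@@]1(C)CC[C@H]2[C@@](C)(CC=O)[C@H](C(C)(C)C(=O)OC)CC[C@@]2(C)O1 | intermediate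
26 | [(2R,4aS,5S,6R,8aR)-2-ethenyl-6-(1-methoxy-2-methyl-1-oxopropan-2-yl)-2,5,8a-trimethyloctahydro-2H-chromen-5-yl]acetic acid | C=C[C@@]1(C)CC[C@H]2[C@@](C)(CC(=O)O)[C@H](C(C)(C)C(=O)OC)CC[C@@]2(C)O1 | intermediate
27 | 2-[(2R,4aS,5S,6R,8aR)-5-(carboxymethyl)-2-ethenyl-2,5,8a-trimethyloctahydro-2H-chromen-6-yl]-2-methylpropanoic acid (CNP0186744.1) | C=C[C@@]1(C)CC[C@H]2[C@@](C)(CC(=O)O)[C@H](C(C)(C)C(=O)O)CC[C@@]2(C)O1 | target

Total step count: 14.
Longest linear sequence: 11 steps (10 → 27, steps 4 to 14); the linalool branch (steps 1 to 3) joins at step 9.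

Steps most likely to fail

Step 12 (key bicyclisation). The aluminium-complexed enal may isomerise from Z to E before ring closure, which would remove the allylic-strain control at C5. The tertiary allylic C–O bond may ionise under the Lewis acid, or the tertiary cation may lose a proton instead of being captured by oxygen. Fallback, setting out from 22 and returning at 25: the two bond formations are separated. Silylation of the tertiary hydroxyl with N-(trimethylsilyl)imidazole should give the trimethylsilyl ether of 22 F1. Me2AlCl then induces only the conjugate ene-type closure of the cyclohexane (proton loss from the methyl group of the tertiary cation), and acidic work-up, which also removes the silyl group, should give the monocyclic exo-methylene hydroxy aldehyde F2. Iodoetherification (I2, NaHCO3, MeCN, 0 °C) closes the oxane on the only face that the axial side chain can reach and should give the iodomethyl oxane F3. Radical deiodination (Bu3SnH, AIBN, PhH, 80 °C) then returns to 25.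

Step 8 (allylic alkylation). Attack may occur at the unsubstituted allyl terminus or along the dienyl system, turnover may be low with the hindered tetrasubstituted ketene acetal, or the enantioselectivity may be eroded. Fallback, setting out from 15 and returning at 18: acylation with isobutyryl chloride and pyridine should give the isobutyrate of 15 F4. Enolisation at −78 °C with chiral trans-2-bromo-4,5-diphenyl-1,3-bis(p-tolylsulfonyl)-1,3,2-diazaborolidine (the enantiomer that gives the (3R) acid, chosen on the chair model) and i-Pr2NEt gives the boron ketene acetal F5 (not isolated). Its enantioselective Ireland–Claisen rearrangement through a chair transition state should give, after hydrolytic work-up, (3R,4Z)-6-[(tert-butyldimethylsilyl)oxy]-3-ethenyl-2,2,4-trimethylhex-4-enoic acid F6. Methylation (TMSCHN2, MeOH/toluene) returns to 18.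

Step 3 (iodo-olefination). The ylide may decompose or lose iodine, giving low conversion, and the Z/E ratio may be poor, which would carry over into the olefin geometry that the key step depends on. Fallback, setting out from 4 and returning at 20: Corey–Fuchs-type dibromo-olefination (CBr4, PPh3, Et3N, CH2Cl2) should give (3R)-6,6-dibromo-3-methyl-3-[(triethylsilyl)oxy]hexa-1,5-diene F7. A palladium-catalysed Negishi monomethylation (MeZnCl, Pd(DPEphos)Cl2), which selectively replaces the bromine trans to the chain, should give (3R,6Z)-7-bromo-3-methyl-3-[(triethylsilyl)oxy]octa-1,6-diene F8. F8 takes the place of 9 in the B-alkyl Suzuki coupling of step 9 (Cs2CO3 as base) and so returns to 20.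

Further compounds
F1 | step 12 | methyl (3R,6Z,10R)-2,2,6,10-tetramethyl-3-[(2Z)-4-oxobut-2-en-2-yl]-10-[(trimethylsilyl)oxy]dodeca-6,11-dienoate | C=C[C@@](O[Si](C)(C)C)(C)CC/C=C(/C)CC[C@@H](C(C)(C)C(=O)OC)/C(C)=C\C=O
F2 | step 12 | monocyclic exo-methylene hydroxy aldehyde (cyclohexane closed, oxane open, ring centres as in 25) | C=C[C@@](O)(C)CC[C@H]1[C@@](C)(CC=O)[C@H](C(C)(C)C(=O)OC)CCC1=C
F3 | step 12 | 8a-(iodomethyl) analogue of 25 (iodomethyl in place of the C8a methyl) | C=C[C@@]1(C)CC[C@H]2[C@@](C)(CC=O)[C@H](C(C)(C)C(=O)OC)CC[C@@]2(CI)O1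
F4 | step 8 | (2E,4Z)-6-[(tert-butyldimethylsilyl)oxy]-4-methylhexa-2,4-dien-1-yl 2-methylpropanoate | CC(C)C(=O)OC/C=C/C(C)=C\CO[Si](C)(C)C(C)(C)C
F5 | step 8 | boron ketene acetal of F4 with the trans-4,5-diphenyl-1,3-bis(p-tolylsulfonyl)-1,3,2-diazaborolidin-2-yl group (one enantiomer; ring stereocentres left unspecified in the SMILES) | CC(C)=C(OC/C=C/C(C)=C\CO[Si](C)(C)C(C)(C)C)OB1N(S(=O)(=O)c2ccc(C)cc2)C(c2ccccc2)C(c2ccccc2)N1S(=O)(=O)c1ccc(C)cc1
F6 | step 8 | (3R,4Z)-6-[(tert-butyldimethylsilyl)oxy]-3-ethenyl-2,2,4-trimethylhex-4-enoic acid | C=C[C@@H](C(C)(C)C(=O)O)/C(C)=C\CO[Si](C)(C)C(C)(C)C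
F7 | step 3 | (3R)-6,6-dibromo-3-methyl-3-[(triethylsilyl)oxy]hexa-1,5-diene | C=C[C@@](O[Si](CC)(CC)CC)(C)CCC=C(Br)Br
F8 | step 3 | (3R,6Z)-7-bromo-3-methyl-3-[(triethylsilyl)oxy]octa-1,6-diene | C=C[C@@](O[Si](CC)(CC)CC)(C)CC/C=C(\Br)C
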